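**Plan**
- Retrosynthesis: the two S–O bonds at O3 and O7 are cut first, then O1–C8a of the pyranone (ring C), then C2–C3 (aldol) and C4–C4a (aryl ketone formation).
- Forward: an A-ring aryllithium is acylated by a benzyloxyacetyl Weinreb amide (C4–C4a); aldol addition to 3,4-diacetoxybenzaldehyde (C2–C3) and oxidation give the diaryl 2-benzyloxy-1,3-diketone; ring C is closed last by O1–C8a; debenzylation, 3,7-disulfation and deacetylation follow.
- Enabling feature: in ring A, C5 and C7 carry oxygen and C8a is the only C–H ortho to the C4 carbonyl. C8a is meta to both C5–O and C7–O, so ring A must come from a 2,4-dioxygenated aryl ketone (a 3,5-dioxygenated one would end as the 6,8-pattern).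
- Because C8a lies on a node of the arene HOMO, the C–H bond is selected by palladium held on the enolate oxygen, with the anode as oxidant, and not by hole density in the ring.
- Protecting groups: benzyl on O3/O5/O7 (removed together; O5–H then stays unreactive through its hydrogen bond to C4=O), acetyl on O3'/O4' (deactivates ring B in the key step, removed last).
- Stereochemistry: the target has no stereocentre; those of the aldol and the diketone are erased by oxidation and ring closure.

Key step: step 6

Remark: the target is achiral, so no enantiomer has to be selected; the sulfates are drawn as free acids, and 13 and 14 would be handled as their pyridinium and ammonium salts, which are treated as the same compounds.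

**Step 1**
Reactants: 1 4-bromoresorcinol (4-bromobenzene-1,3-diol)
Product: 2 2,4-bis(benzyloxy)-1-bromobenzene
Conditions: BnBr, K2CO3, DMF, 60 °C
Reagents that add atoms: benzyl bromide, BrCc1ccccc1
Why: Williamson etherification, in which carbonate deprotonates both phenols and the phenoxides displace bromide from benzyl bromide by SN2.

**Step 2**
Reactants: 2 2,4-bis(benzyloxy)-1-bromobenzene; 3 2-(benzyloxy)-N-methoxy-N-methylacetamide
Product: 5 2-(benzyloxy)-1-[2,4-bis(benzyloxy)phenyl]ethan-1-one, via [2,4-bis(benzyloxy)phenyl]lithium 4 (not isolated)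
Conditions: n-BuLi, THF, −78 °C; then 3, −78 → 0 °C; aq. HCl
Reagents that add atoms: none
Why: Bromine–lithium exchange is far faster at −78 °C than deprotonation of the benzyl ethers, and the aryllithium adds only once to the Weinreb amide because the chelated tetrahedral adduct persists until the acidic quench (Weinreb ketone synthesis).

**Step 3**
Reactants: 6 3,4-dihydroxybenzaldehyde
Product: 7 3,4-diacetoxybenzaldehyde (4-formyl-1,2-phenylene diacetate)
Conditions: Ac2O, pyridine, 0 °C → rt
Reagents that add atoms: acetic anhydride, CC(=O)OC(C)=O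
Why: Pyridine-promoted O-acetylation of both phenols, which leaves the aldehyde untouched.

**Step 4**
Reactants: 5 2-(benzyloxy)-1-[2,4-bis(benzyloxy)phenyl]ethan-1-one; 7 3,4-diacetoxybenzaldehyde
Product: 9 4-{3-[2,4-bis(benzyloxy)phenyl]-2-(benzyloxy)-1-hydroxy-3-oxopropyl}-1,2-phenylene diacetate (racemic syn/anti mixture), via lithium enolate 8 (not isolated)
Conditions: LiHMDS, THF, −78 °C; then 7, −78 °C; AcOH quench at −78 °C
Reagents that add atoms: none
Why: Lithium enolate aldol addition, in which the chelated (Z)-enolate should add to the non-enolisable aldehyde much faster at −78 °C than it attacks the aryl acetates; the configuration at the two new stereocentres is immaterial because both are erased in steps 5 and 6.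

**Step 5**
Reactants: 9 the aldol adduct
Product: 10 4-{3-[2,4-bis(benzyloxy)phenyl]-2-(benzyloxy)-3-oxopropanoyl}-1,2-phenylene diacetate (racemic in the keto form, enolisable)
Conditions: IBX, EtOAc, 77 °C
Reagents that add atoms: none
Why: IBX oxidation of a β-hydroxy ketone to the β-diketone, a neutral oxidation that avoids retro-aldol cleavage and leaves benzyl ethers and aryl acetates alone.

**Step 6**
Reactants: 10 the diaryl 2-benzyloxy-1,3-diketone
Product: 11 3',4'-di-O-acetyl-3,5,7-tri-O-benzylquercetin
Conditions: Pd(OAc)2 (10 mol %), N-acetylglycine (20 mol %), KOAc (0.5 equiv), n-Bu4NPF6, HFIP–AcOH, 50 °C; divided cell, graphite-felt anode, Pt cathode, constant current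
Reagents that add atoms: none
Why: Proposed new method: Pd(II) bound to the enolate oxygen on C2 (diketone in its sickle conformation, C4=O turned outward) should cleave C8a–H by acetate-assisted concerted metalation–deprotonation to a seven-membered palladacycle, which the anode oxidises to Pd(IV); C8a–O1 reductive elimination then closes the pyranone and returns Pd(II), while the cathode reduces the released protons to H2. The closest known reactions are the Pd(II)/Pd(IV) C–H lactonisation of 2-arylbenzoic acids, which passes through the same seven-membered palladacycle with a carboxylate in place of this vinylogous carboxylate, and palladium-catalysed directed aryl C–H acetoxylation with the anode as terminal oxidant. Ring C is closed as a six-membered ring by C–O reductive elimination, formally a 6-endo attack of O1 on the C4a=C8a bond, and no stereocentre is formed because C3 becomes sp2. Site selectivity is geometric: on ring A only C8a–H is ortho to the C4 acyl group and within reach of O1-bound palladium, which matters because C8a is meta to both benzyloxy groups and lies on a node of the arene HOMO, so an uncatalysed radical-cation closure would not be directed there. Selectivity for ring A over ring B rests on the two acetoxy groups, which make the ortho C–H bonds of ring B poorer partners for electrophilic palladation than that of the benzyloxy-substituted ring A. Because only the palladacycle has to be oxidised, the anode potential can stay below that needed to oxidise the dialkoxyarene or the benzyl ethers.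

**Step 7**
Reactants: 11 3',4'-di-O-acetyl-3,5,7-tri-O-benzylquercetin
Product: 12 3',4'-di-O-acetylquercetin
Conditions: H2 (1 atm), 10% Pd/C, EtOAc–THF, rt
Reagents that add atoms: none
Why: Catalytic hydrogenolysis of the three O-benzyl groups under neutral conditions, which should leave the aryl acetates and the chromone double bond intact.

**Step 8**
Reactants: 12 3',4'-di-O-acetylquercetin
Product: 13 3',4'-di-O-acetylquercetin 3,7-bis(hydrogen sulfate) (carried on as the bis-pyridinium salt)
Conditions: SO3·pyridine (3 equiv), pyridine, 0 °C → rt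
Reagents that add atoms: sulfur trioxide–pyridine complex, [O-]S(=O)(=O)[n+]1ccccc1
Why: O-sulfonation of phenols with an amine–sulfur trioxide complex, in which the acidic 7-OH and the 3-OH should react while 5-OH is held in its hydrogen bond to C4=O and O3'/O4' are acetylated.

**Step 9**
Reactants: 13 3',4'-di-O-acetylquercetin 3,7-bis(hydrogen sulfate)
Product: 14 quercetin 3,7-di-O-sulfate
Conditions: NH3 (7 M in MeOH), 0 °C → rt, argon
Reagents that add atoms: none
Why: Ammonolysis of the two aryl acetates, to which aryl sulfate monoester anions are inert; exclusion of air protects the liberated catechol.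

**Compound list**
1 | 4-bromoresorcinol (4-bromobenzene-1,3-diol) | Oc1ccc(Br)c(O)c1 | starting material
2 | 2,4-bis(benzyloxy)-1-bromobenzene | Brc1ccc(OCc2ccccc2)cc1OCc1ccccc1 | intermediate
3 | 2-(benzyloxy)-N-methoxy-N-methylacetamide | CON(C)C(=O)COCc1ccccc1 | starting material
4 | [2,4-bis(benzyloxy)phenyl]lithium (not isolated) | [Li]c1ccc(OCc2ccccc2)cc1OCc1ccccc1 | intermediate
5 | 2-(benzyloxy)-1-[2,4-bis(benzyloxy)phenyl]ethan-1-one | O=C(COCc1ccccc1)c1ccc(OCc2ccccc2)cc1OCc1ccccc1 | intermediate
6 | 3,4-dihydroxybenzaldehyde | O=Cc1ccc(O)c(O)c1 | starting material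
7 | 3,4-diacetoxybenzaldehyde | CC(=O)Oc1ccc(C=O)cc1OC(C)=O | intermediate
8 | lithium (Z)-enolate of 5 (not isolated) | [Li]O/C(=C\OCc1ccccc1)c1ccc(OCc2ccccc2)cc1OCc1ccccc1 | intermediate
9 | 4-{3-[2,4-bis(benzyloxy)phenyl]-2-(benzyloxy)-1-hydroxy-3-oxopropyl}-1,2-phenylene diacetate (racemic syn/anti mixture, configuration not defined) | CC(=O)Oc1ccc(C(O)C(OCc2ccccc2)C(=O)c2ccc(OCc3ccccc3)cc2OCc2ccccc2)cc1OC(C)=O | intermediate
10 | 4-{3-[2,4-bis(benzyloxy)phenyl]-2-(benzyloxy)-3-oxopropanoyl}-1,2-phenylene diacetate (racemic in the keto form, enolisable) | CC(=O)Oc1ccc(C(=O)C(OCc2ccccc2)C(=O)c2ccc(OCc3ccccc3)cc2OCc2ccccc2)cc1OC(C)=O | intermediate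
11 | 3',4'-di-O-acetyl-3,5,7-tri-O-benzylquercetin | CC(=O)Oc1ccc(-c2oc3cc(OCc4ccccc4)cc(OCc4ccccc4)c3c(=O)c2OCc2ccccc2)cc1OC(C)=O | intermediate
12 | 3',4'-di-O-acetylquercetin | CC(=O)Oc1ccc(-c2oc3cc(O)cc(O)c3c(=O)c2O)cc1OC(C)=O | intermediate
13 | 3',4'-di-O-acetylquercetin 3,7-bis(hydrogen sulfate) | CC(=O)Oc1ccc(-c2oc3cc(OS(=O)(=O)O)cc(O)c3c(=O)c2OS(=O)(=O)O)cc1OC(C)=O | intermediate
14 | quercetin 3,7-di-O-sulfate | O=c1c(OS(=O)(=O)O)c(-c2ccc(O)c(O)c2)oc2cc(OS(=O)(=O)O)cc(O)c12 | target

**Totals**
Total step count: 9. Longest linear sequence: 8 steps (steps 1, 2, 4, 5, 6, 7, 8, 9); step 3 is a one-step branch.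

**Steps most likely to fail**

1. Step 6. Palladium may be sequestered as the O,O-chelate of the diketonate without C–H cleavage. Palladation may occur on ring B. Acetate may be transferred to C8a in place of the enol oxygen. The enol may be oxidised directly at the anode.

   The fallback uses known chemistry, sets out from Weinreb amide 3 and returns at 11. Purchased 1,3-bis(benzyloxy)-5-bromobenzene F1 would be iodinated (NIS, cat. TFA, MeCN), mainly at the carbon between bromine and a benzyloxy group, to give 1,5-bis(benzyloxy)-3-bromo-2-iodobenzene F2. Iodine–magnesium exchange (i-PrMgCl·LiCl, THF, −40 °C) would give [2,4-bis(benzyloxy)-6-bromophenyl]magnesium chloride F3, which with 3 should give 2-(benzyloxy)-1-[2,4-bis(benzyloxy)-6-bromophenyl]ethan-1-one F4. As in steps 4 and 5, the lithium (Z)-enolate of this ketone F5 would add to 7 to give 4-{3-[2,4-bis(benzyloxy)-6-bromophenyl]-2-(benzyloxy)-1-hydroxy-3-oxopropyl}-1,2-phenylene diacetate F6, and IBX would give 4-{3-[2,4-bis(benzyloxy)-6-bromophenyl]-2-(benzyloxy)-3-oxopropanoyl}-1,2-phenylene diacetate F7. Copper-catalysed intramolecular O-arylation of the enolate (CuI, 1,10-phenanthroline, K3PO4, toluene, 80 °C; Ullmann type) would then form O1–C8a at the brominated carbon and give 11.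

2. Step 8. Sulfation of the hindered 3-OH may stay incomplete, the chelated 5-OH may be sulfated with excess reagent, or acetyl groups may migrate in the basic medium, giving anionic mixtures that are hard to separate.

   The fallback sets out from 12 and returns at 13. Treatment with 2,2,2-trichloroethyl chlorosulfate (Et3N, DMAP, THF) would give the neutral, silica-stable 3',4'-di-O-acetylquercetin 3,7-bis(2,2,2-trichloroethyl sulfate) F8, which can be purified from under- and over-sulfated material. Zinc dust and ammonium formate in methanol would then unmask both sulfates to give 13.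

3. Step 4. Acetyl groups may be transferred from the aryl acetates to the enolate or the lithium aldolate, and retro-aldol cleavage may occur on warming.

   The fallback sets out from 7, is joined by 5 and returns at 10, bypassing 9 and step 5. Pinnick oxidation of 7 (NaClO2, NaH2PO4, 2-methyl-2-butene, t-BuOH–H2O) would give 3,4-diacetoxybenzoic acid F9, and oxalyl chloride with catalytic DMF would give 3,4-diacetoxybenzoyl chloride F10. C-acylation of ketone 5 with this chloride under soft enolisation (MgBr2·OEt2, i-Pr2NEt, CH2Cl2, rt; Claisen-type) would give 10 directly without strong base.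

**Further compounds**
F1 | step 6 | 1,3-bis(benzyloxy)-5-bromobenzene (purchased building block) | Brc1cc(OCc2ccccc2)cc(OCc2ccccc2)c1
F2 | step 6 | 1,5-bis(benzyloxy)-3-bromo-2-iodobenzene | Brc1cc(OCc2ccccc2)cc(OCc2ccccc2)c1I
F3 | step 6 | [2,4-bis(benzyloxy)-6-bromophenyl]magnesium chloride | Cl[Mg]c1c(Br)cc(OCc2ccccc2)cc1OCc1ccccc1
F4 | step 6 | 2-(benzyloxy)-1-[2,4-bis(benzyloxy)-6-bromophenyl]ethan-1-one | O=C(COCc1ccccc1)c1c(Br)cc(OCc2ccccc2)cc1OCc1ccccc1
F5 | step 6 | lithium (Z)-enolate of F4 | [Li]O/C(=C\OCc1ccccc1)c1c(Br)cc(OCc2ccccc2)cc1OCc1ccccc1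
F6 | step 6 | 4-{3-[2,4-bis(benzyloxy)-6-bromophenyl]-2-(benzyloxy)-1-hydroxy-3-oxopropyl}-1,2-phenylene diacetate (racemic syn/anti mixture) | CC(=O)Oc1ccc(C(O)C(OCc2ccccc2)C(=O)c2c(Br)cc(OCc3ccccc3)cc2OCc2ccccc2)cc1OC(C)=O
F7 | step 6 | 4-{3-[2,4-bis(benzyloxy)-6-bromophenyl]-2-(benzyloxy)-3-oxopropanoyl}-1,2-phenylene diacetate | CC(=O)Oc1ccc(C(=O)C(OCc2ccccc2)C(=O)c2c(Br)cc(OCc3ccccc3)cc2OCc2ccccc2)cc1OC(C)=O
F8 | step 8 | 3',4'-di-O-acetylquercetin 3,7-bis(2,2,2-trichloroethyl sulfate) | CC(=O)Oc1ccc(-c2oc3cc(OS(=O)(=O)OCC(Cl)(Cl)Cl)cc(O)c3c(=O)c2OS(=O)(=O)OCC(Cl)(Cl)Cl)cc1OC(C)=O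
F9 | step 4 | 3,4-diacetoxybenzoic acid | CC(=O)Oc1ccc(C(=O)O)cc1OC(C)=O
F10 | step 4 | 3,4-diacetoxybenzoyl chloride | CC(=O)Oc1ccc(C(Cl)=O)cc1OC(C)=O
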